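**Retrosynthetic overview**

- The target is (3S)-7-hydroxy-8,2',3',4',5'-pentamethoxyisoflavan. It is traced back, by hydrogenolysis of a C4 hydroxyl and an O-benzyl group, to a cis-(3S,4S)-isoflavan-4-ol, and this to a flat isoflavone by an asymmetric transfer-hydrogenation cascade with dynamic kinetic resolution, which sets C3.
- The pyranone ring of the isoflavone is cut at C2–C3 and at O1–C8a, giving an acyclic 2',4'-difluoro-3'-methoxy deoxybenzoin and benzyl formate. The formate supplies C2 and O1, and its benzyloxide half then replaces the C7 fluoride to give the protected C7 oxygen.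
- Enabling feature: C3 is benzylic to ring B and one carbon away from ring-A carbon C4a. With C4 raised to a ketone, C3 becomes an acidic deoxybenzoin methylene, and the same carbonyl lies ortho to C8a and para to C7 of ring A. One temporary carbonyl therefore activates the carbon nucleophile (C3) and both SNAr sites (C8a–F, C7–F); steps 4 and 5 remove it.
- The deoxybenzoin comes from Pd-catalysed α-arylation of the difluoro aryl methyl ketone with the bromide of 1,2,3,4-tetramethoxybenzene. Rings A and B are bought; the pyran ring is the only ring formed (step 3).

Key step: step 3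

Remark: the three starting materials are taken as catalogue compounds (the fluorinated aryl methyl ketone is the least common of them).

**Step 1**
Reactants: 1 1,2,3,4-tetramethoxybenzene
Product: 2 1-bromo-2,3,4,5-tetramethoxybenzene
Conditions: NBS (1.0 equiv), MeCN, 0 °C → rt
Reagents that add atoms: N-bromosuccinimide, O=C1CCC(=O)N1Br
Why: Electrophilic aromatic bromination (SEAr) of a strongly activated arene whose two free positions are equivalent, so a single regioisomer should result and one equivalent of NBS limits dibromination.

**Step 2**
Reactants: 2 1-bromo-2,3,4,5-tetramethoxybenzene; 3 1-(2,4-difluoro-3-methoxyphenyl)ethan-1-one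
Product: 4 1-(2,4-difluoro-3-methoxyphenyl)-2-(2,3,4,5-tetramethoxyphenyl)ethan-1-one
Conditions: Pd2(dba)3 (2 mol%), XPhos (5 mol%), K3PO4 (2.5 equiv), toluene, 90 °C
Reagents that add atoms: none
Why: Buchwald–Hartwig-type Pd-catalysed α-arylation of a methyl ketone enolate with an aryl bromide, in which the bulky biarylphosphine should cope with the ortho-methoxy bromide, the weak phosphate base should leave both C–F bonds untouched, and the more acidic, more hindered product should rest as its enolate and so resist a second arylation.

**Step 3**
Reactants: 4 1-(2,4-difluoro-3-methoxyphenyl)-2-(2,3,4,5-tetramethoxyphenyl)ethan-1-one; 5 benzyl formate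
Product: 8 7-(benzyloxy)-8-methoxy-3-(2,3,4,5-tetramethoxyphenyl)-4H-chromen-4-one, via formyl ketone sodium enolate 6 (not isolated), via 7-fluoroisoflavone 7 (not isolated)
Conditions: NaH (2.5 equiv), 5 (3 equiv), THF, 0 °C → rt; then DMF added after H2 evolution has ended, 80 °C; aq. NH4Cl
Reagents that add atoms: none
Why: NaH deprotonates C3 of 4 (benzylic to ring B and α to the C4 ketone) and the enolate undergoes Claisen C-formylation with 5 (C2–C3 bond), giving the chelate-stabilised enolate 6 and benzyl alcohol; on warming, the formyl-derived enolate oxygen displaces the C8a fluoride by intramolecular SNAr through a Meisenheimer adduct stabilised by the ortho C4 carbonyl (O1–C8a bond, 7), and benzyloxide, regenerated from the benzyl alcohol by the second equivalent of NaH, then displaces the C7 fluoride para to that carbonyl to give 8. The closest known reaction types are the formate Claisen condensation of deoxybenzoins used in classical isoflavone synthesis, the Grohe-type SNAr cyclisation of 2-fluorobenzoyl enol and enamine systems (including 3-methoxy-2,4,5-trifluorobenzoyl cases of the quinolone series) and the SNAr exchange of the 7-fluoride of 4-quinolones and chromones. The pyranone ring, the only ring formed, closes by attack of O1 on sp2 carbon C8a in a six-membered addition–elimination (6-exo-trig with respect to the C8–C8a bond). No stereocentre is created, since C3 is sp2 in 8; it is set in step 4. The step needs C- rather than O-formylation, closure at C8a rather than C7, and benzyloxide attack at C7 rather than C8a: the first follows from the thermodynamic preference for the stabilised 1,3-dicarbonyl enolate, the second from geometry (only C8a is within reach of the enolate oxygen), and the third because before ring closure the substrate is an anionic, SNAr-deactivated enolate and after it only the C7 fluoride is left, while premature attack at C7 would still lead to 8.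

**Step 4**
Reactants: 8 7-(benzyloxy)-8-methoxy-3-(2,3,4,5-tetramethoxyphenyl)-4H-chromen-4-one
Product: 10 (3S,4S)-7-(benzyloxy)-8-methoxy-3-(2,3,4,5-tetramethoxyphenyl)chroman-4-ol, via racemising isoflavanone 9 (not isolated)
Conditions: RuCl[(S,S)-TsDPEN](p-cymene) (3 mol%), HCO2H–Et3N (5:2), EtOAc, 40 °C
Reagents that add atoms: none
Why: Noyori–Ikariya asymmetric transfer hydrogenation run as a cascade, in which Ru–H should first add 1,4 to the chromone to give isoflavanone 9, whose C3–H (α to the ketone and benzylic) epimerises through the enol under Et3N, while the (S,S)-catalyst reduces the (3S)-ketone fastest from the face anti to the 3-aryl group (dynamic kinetic resolution), so that C4 (S, the sense this catalyst enantiomer gives with 4-chromanone) and C3 (S, cis to the hydroxyl) are both set by the catalyst.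

**Step 5**
Reactants: 10 (3S,4S)-7-(benzyloxy)-8-methoxy-3-(2,3,4,5-tetramethoxyphenyl)chroman-4-ol
Product: 12 (3S)-8-methoxy-3-(2,3,4,5-tetramethoxyphenyl)chroman-7-ol, via debenzylated diol 11 (not isolated)
Conditions: H2 (1–3 bar), 10% Pd/C, EtOH–AcOH (10:1), rt
Reagents that add atoms: none
Why: Pd-catalysed hydrogenolysis should cleave the O-benzyl ether and then the C4–OH bond, a benzylic C–O bond activated by the ortho ring oxygen O1 and the para C7 oxygen, while C3 is not involved and keeps its configuration (the descriptor stays S).

**Compound list**

1 | 1,2,3,4-tetramethoxybenzene | COc1ccc(OC)c(OC)c1OC | starting material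
2 | 1-bromo-2,3,4,5-tetramethoxybenzene | COc1cc(Br)c(OC)c(OC)c1OC | intermediate
3 | 1-(2,4-difluoro-3-methoxyphenyl)ethan-1-one | CC(=O)c1ccc(F)c(OC)c1F | starting material
4 | 1-(2,4-difluoro-3-methoxyphenyl)-2-(2,3,4,5-tetramethoxyphenyl)ethan-1-one | COc1cc(CC(=O)c2ccc(F)c(OC)c2F)c(OC)c(OC)c1OC | intermediate
5 | benzyl formate | O=COCc1ccccc1 | starting material
6 | (Z)-1-(2,4-difluoro-3-methoxyphenyl)-3-hydroxy-2-(2,3,4,5-tetramethoxyphenyl)prop-2-en-1-one (hydroxymethylene ketone, present in the flask as its sodium enolate) | O/C=C(/c1cc(OC)c(OC)c(OC)c1OC)C(=O)c1ccc(F)c(OC)c1F | intermediate (not isolated)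
7 | 7-fluoro-8-methoxy-3-(2,3,4,5-tetramethoxyphenyl)-4H-chromen-4-one | COc1cc(C2=COc3c(ccc(F)c3OC)C2=O)c(OC)c(OC)c1OC | intermediate (not isolated)
8 | 7-(benzyloxy)-8-methoxy-3-(2,3,4,5-tetramethoxyphenyl)-4H-chromen-4-one | COc1cc(C2=COc3c(ccc(OCc4ccccc4)c3OC)C2=O)c(OC)c(OC)c1OC | intermediate
9 | 7-(benzyloxy)-8-methoxy-3-(2,3,4,5-tetramethoxyphenyl)chroman-4-one (racemic, C3 configurationally labile) | COc1cc(C2COc3c(ccc(OCc4ccccc4)c3OC)C2=O)c(OC)c(OC)c1OC | intermediate (not isolated)
10 | (3S,4S)-7-(benzyloxy)-8-methoxy-3-(2,3,4,5-tetramethoxyphenyl)chroman-4-ol (cis) | COc1cc([C@H]2COc3c(ccc(OCc4ccccc4)c3OC)[C@H]2O)c(OC)c(OC)c1OC | intermediate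
11 | (3S,4S)-8-methoxy-3-(2,3,4,5-tetramethoxyphenyl)chromane-4,7-diol | COc1cc([C@H]2COc3c(ccc(O)c3OC)[C@H]2O)c(OC)c(OC)c1OC | intermediate (not isolated)
12 | (3S)-8-methoxy-3-(2,3,4,5-tetramethoxyphenyl)chroman-7-ol | COc1cc([C@H]2COc3c(ccc(O)c3OC)C2)c(OC)c(OC)c1OC | target

**Step count and risks**

Total step count: 5. Longest linear sequence: 5 steps (1 → 2 → 4 → 8 → 10 → 12).

Steps most likely to fail:

Step 3. Benzyloxide may attack the C8a fluoride intermolecularly before the pyranone ring has closed, or the formyl group may be lost again by retro-Claisen cleavage at the temperature the SNAr closure needs. The fallback separates the three events and brings in the C1 unit at the amide-acetal level, with the ring oxygen coming from water. It sets out from 4, which is condensed with N,N-dimethylformamide dimethyl acetal (toluene, 100 °C) to the enaminone (E)-1-(2,4-difluoro-3-methoxyphenyl)-3-(dimethylamino)-2-(2,3,4,5-tetramethoxyphenyl)prop-2-en-1-one F1 (its double-bond geometry is immaterial). Mild acid hydrolysis (aq. HCl, THF, rt) should give the hydroxymethylene ketone 6, now isolated. K2CO3 in DMF at 80 °C should close it to 7 with no alkoxide present, and benzyl alcohol with Cs2CO3 in DMSO at 60 °C should convert 7 into 8, where the fallback comes back to the route.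

Step 4. The ruthenium hydride may fail to reduce the electron-rich, 7-alkoxy-deactivated vinylogous ester (stalled conjugate reduction), or carbonyl reduction may run ahead of it. The fallback takes the conjugate reduction away from the catalyst: it sets out from 8, which is reduced 1,4 with L-Selectride (THF, −78 °C) to the isoflavanone 9, isolated as the racemate. Compound 9 is then submitted to a ketone-only transfer hydrogenation with dynamic kinetic resolution (same (S,S)-catalyst, HCO2H–Et3N, DBU as additional racemisation base if needed) and comes back to the route at 10.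

Step 5. Acid-assisted dehydration of the C4 carbinol to the isoflav-3-ene followed by unselective re-hydrogenation would erode the configuration at C3, or the reaction may stall after debenzylation. The fallback replaces surface hydrogenolysis of the C4–O bond by ionic deoxygenation: it sets out from 10, which is treated with Et3SiH and CF3CO2H (CH2Cl2, −20 → 0 °C) so that hydride capture of the oxygen-stabilised C4 cation outruns loss of H3, giving (S)-7-(benzyloxy)-8-methoxy-3-(2,3,4,5-tetramethoxyphenyl)chromane F2. Neutral hydrogenolysis of the benzyl ether (H2, Pd/C, EtOAc–MeOH, rt) then comes back to the route at 12.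

**Further compounds**

F1 | step 3 | (E)-1-(2,4-difluoro-3-methoxyphenyl)-3-(dimethylamino)-2-(2,3,4,5-tetramethoxyphenyl)prop-2-en-1-one | CN(C)/C=C(\c1cc(OC)c(OC)c(OC)c1OC)C(=O)c1ccc(F)c(OC)c1F
F0 | step 4 | none | none
F2 | step 5 | (S)-7-(benzyloxy)-8-methoxy-3-(2,3,4,5-tetramethoxyphenyl)chromane | COc1cc([C@H]2COc3c(ccc(OCc4ccccc4)c3OC)C2)c(OC)c(OC)c1OC
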